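**Retrosynthetic overview**
- The caffeoyl group is detached at the C3–O ester bond, which leaves a 1-O-silylated 3β,8α-diol and bis-silylated caffeic acid.
- The diol is traced back through the C8 ketone (dissolving metal), the C3 α-methylene ketone (Luche), the C1 vinylogous ester (iBu2AlH) and the C4 ketone (methylenation, C15) to a trans-fused 3-methoxy-2-ene-1,4-dione with C8 masked as a silyl enol ether.
- That enedione is cut across C9–C10 and C5–C6 (Diels–Alder) into 2-methoxy-5-methyl-1,4-benzoquinone and 2-silyloxy-3-isopropylbutadiene.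
- Feature used: ring A bears O on C1 and C3, an sp2 carbon at C4 and the methyl-bearing quaternary C10, which is the quinone's own pattern with its methyl-substituted C=C as the C5–C10 fusion bond. C1, C3, C5, C7 and C8 are all equatorial and each is, or adjoins, a former carbonyl carbon, so all can be relayed from C10.
- Ring order: ring A is bought as the quinone, ring B is closed by the cycloaddition, then C15 and last the caffeate are attached.

Key step: step 6

Assumption and convention: eudesmane numbering is used (C14 is the methyl on C10, C15 the exocyclic CH2 on C4). The target is read as the (1R,3S,5S,7R,8S,10R) isomer, that is 10β-CH3, 5α-H, 1β-OH, 3β-acyloxy, 7β-isopropyl and 8α-OH on a trans-decalin. The (R,R) antipode of the diol ligand is assumed to deliver 10R and would be exchanged for (S,S) if a pilot run showed the opposite sense.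

**Route**

Step 1
Reactants: 1 2-methoxy-5-methylphenol
Product: 2 2-methoxy-5-methyl-1,4-benzoquinone
Conditions: (KSO3)2NO (2.2 equiv), KH2PO4 buffer, H2O/acetone, 0 → 23 °C
Reagents that add atoms: potassium nitrosodisulfonate (Fremy's salt), [K+].[K+].[O]N(S(=O)(=O)[O-])S(=O)(=O)[O-]
Why: Teuber oxidation, in which one nitrosodisulfonate radical removes the phenolic hydrogen and a second oxygenates the free para position, gives the 1,4-quinone with the methoxy and methyl groups on different alkenes.

Step 2
Reactants: 3 isovaleraldehyde (3-methylbutanal)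
Product: 4 2-isopropylacrolein (3-methyl-2-methylenebutanal)
Conditions: 37% aq. CH2O, pyrrolidine (10 mol%), EtCO2H (10 mol%), iPrOH, 45 °C; distillation
Reagents that add atoms: formaldehyde, C=O
Why: Amine-catalysed Mannich condensation followed by loss of the amine (α-methylenation of an aldehyde) introduces the future C6 as the terminal CH2 group.

Step 3
Reactants: 4 2-isopropylacrolein
Product: 5 3-isopropylbut-3-en-2-ol (racemic)
Conditions: MeMgBr (1.1 equiv), Et2O, −20 → 0 °C; aq. NH4Cl
Reagents that add atoms: methylmagnesium bromide, C[Mg]Br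
Why: Grignard 1,2-addition to the enal supplies the future C9 as a methyl group, and the racemic carbinol centre is erased in the next step.

Step 4
Reactants: 5 3-isopropylbut-3-en-2-ol
Product: 6 3-isopropylbut-3-en-2-one
Conditions: Dess–Martin periodinane (1.2 equiv), CH2Cl2, 0 → 23 °C; washed and dried solution used directly
Reagents that add atoms: none
Why: Dess–Martin oxidation of the secondary allylic alcohol runs under near-neutral conditions that neither isomerise nor add to the 1,1-disubstituted alkene, and the volatile enone is carried on in solution to limit self-dimerisation.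

Step 5
Reactants: 6 3-isopropylbut-3-en-2-one
Product: 7 2-(triisopropylsilyloxy)-3-isopropylbuta-1,3-diene
Conditions: TIPSOTf (1.1 equiv), Et3N (1.5 equiv), CH2Cl2, 0 °C; filtration through Et3N-deactivated SiO2
Reagents that add atoms: triisopropylsilyl triflate, CC(C)[Si](OS(=O)(=O)C(F)(F)F)(C(C)C)C(C)C
Why: Soft enolisation and O-silylation can take place only at the methyl group because the other α-carbon is sp2, which gives the C6–C9 diene with a bulky silyl group that resists hydrolysis.

Step 6
Reactants: 2 2-methoxy-5-methyl-1,4-benzoquinone; 7 2-(triisopropylsilyloxy)-3-isopropylbuta-1,3-diene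
Product: 8 cis-fused adduct 3-methoxy-8-(triisopropylsilyloxy)-15-nor-5β-eudesma-2,7-diene-1,4-dione (5β-H and 10β-CH3)
Conditions: TiCl2(OiPr)2 (20 mol%), (R,R)-TADDOL (22 mol%), 4 Å MS, toluene/CH2Cl2, −78 → −30 °C
Reagents that add atoms: none
Why: This is a Lewis-acid-promoted quinone Diels–Alder reaction with a 2-silyloxydiene, closest to the chelate-controlled cycloadditions of this quinone under SnCl4 or TiCl4 and to chiral titanium diolate quinone cycloadditions; the tetravalent titanium centre binds the C4 carbonyl oxygen and the C3 methoxy oxygen in a five-membered chelate, so that C4=O, not the more basic vinylogous-ester C1=O, polarises the C5=C10 alkene and C10 becomes the electrophilic β-carbon. The CH2 terminus of the silyl enol ether (C9) bonds to C10 first in an asynchronous suprafacial [4+2] addition (in the extreme a Michael addition followed by enolate closure onto the silyloxyallyl cation) and C6 then bonds to C5. Ring B is thereby closed as a six-membered carbocycle by [4+2] cycloaddition with a cis ring fusion. The quaternary C10 is fixed by the chiral diolate, whose aryl groups screen one face of the chelated quinone, while C5 follows from suprafacial addition and is corrected in step 7; since both diene termini are unsubstituted CH2 groups, endo and exo transition states lead to one and the same adduct. Site selectivity for the methyl-bearing alkene rests on the donor methoxy group deactivating the other alkene and orientation on the two-point chelate; a one-point Lewis acid would sit on the C1 oxygen and invert the orientation, so none is used.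

Step 7
Reactants: 8 cis-fused adduct
Product: 9 trans-fused 3-methoxy-8-(triisopropylsilyloxy)-15-nor-5α-eudesma-2,7-diene-1,4-dione
Conditions: DBU (0.2 equiv), CH2Cl2, 23 °C
Reagents that add atoms: none
Why: Base epimerisation through the extended C4 enolate (conjugated through C3=C2 to C1=O) should equilibrate C5 to the trans-fused decalin with 5α-H anti to C14, as simpler diene adducts of this quinone do, and the quaternary C10 rules out aromatisation.

Step 8
Reactants: 9 trans-fused enedione
Product: 10 3-methoxy-8-(triisopropylsilyloxy)eudesma-2,4(15),7-trien-1-one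
Conditions: Cp2Ti(μ-CH2)(μ-Cl)AlMe2 (Tebbe reagent, 1.2 equiv), pyridine (cat.), THF/toluene, −40 → 0 °C; aq. NaOH
Reagents that add atoms: Tebbe reagent, C[Al-]1(C)C[Ti](C2C=CC=C2)(C2C=CC=C2)[Cl+]1
Why: Tebbe olefination (non-basic titanium methylidene) should convert only the C4 ketone, the more electrophilic and less hindered carbonyl, because C1=O is a vinylogous ester beside the quaternary C10; no enolate forms, so C5 keeps its configuration and C15 is in place.

Step 9
Reactants: 10 3-methoxy-8-(triisopropylsilyloxy)eudesma-2,4(15),7-trien-1-one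
Product: 11 3-methoxy-8-(triisopropylsilyloxy)eudesma-2,4(15),7-trien-1β-ol
Conditions: iBu2AlH (1.2 equiv), CH2Cl2, −78 °C; aq. potassium sodium tartrate; crude used at once
Reagents that add atoms: none
Why: 1,2-Reduction of the vinylogous ester carbonyl delivers hydride axially from the α face, anti to the vicinal axial C14 methyl (the sense seen in reduction of the saturated carbonyl of the Wieland–Miescher ketone), which sets the equatorial 1β-alcohol; the neutral work-up avoids ionisation of the γ-hydroxy enol ether.

Step 10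
Reactants: 11 3-methoxy-8-(triisopropylsilyloxy)eudesma-2,4(15),7-trien-1β-ol
Product: 12 1β-(tert-butyldimethylsilyloxy)-3-methoxy-8-(triisopropylsilyloxy)eudesma-2,4(15),7-triene
Conditions: TBSOTf (1.3 equiv), 2,6-lutidine (3 equiv), CH2Cl2, −78 → −40 °C
Reagents that add atoms: tert-butyldimethylsilyl triflate, CC(C)(C)[Si](C)(C)OS(=O)(=O)C(F)(F)F
Why: Silylation with the silyl triflate in excess hindered base caps the neopentyl-type C1 alcohol at low temperature with no free acid present, so that the C1 oxygen cannot be lost by β-elimination once the C3 ketone is unmasked.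

Step 11
Reactants: 12 1β-(tert-butyldimethylsilyloxy)-3-methoxy-8-(triisopropylsilyloxy)eudesma-2,4(15),7-triene
Product: 13 1β-(tert-butyldimethylsilyloxy)-8-(triisopropylsilyloxy)eudesma-4(15),7-dien-3-one
Conditions: 10% aq. (CO2H)2 on SiO2, CH2Cl2, 0 °C; filtration through NaHCO3; used at once
Reagents that add atoms: water, O
Why: Mild acid hydrolysis of the 2-methoxydiene proceeds by protonation at C2 to an oxocarbenium ion conjugated with C4=C15 and loss of methanol, so the C3 oxygen now comes from water; the tetrasubstituted TIPS enol ether and the TBS ether should react far more slowly.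

Step 12
Reactants: 13 1β-(tert-butyldimethylsilyloxy)-8-(triisopropylsilyloxy)eudesma-4(15),7-dien-3-one
Product: 14 1β-(tert-butyldimethylsilyloxy)-8-(triisopropylsilyloxy)eudesma-4(15),7-dien-3β-ol
Conditions: NaBH4, CeCl3·7H2O, MeOH, −78 °C
Reagents that add atoms: none
Why: Luche reduction gives only 1,2-reduction of the α-methylene ketone, and the small hydride enters axially from the α face as in 3-keto trans-decalins, which sets the equatorial 3β-alcohol.

Step 13
Reactants: 14 1β-(tert-butyldimethylsilyloxy)-8-(triisopropylsilyloxy)eudesma-4(15),7-dien-3β-ol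
Product: 16 1β-(tert-butyldimethylsilyloxy)-3β-hydroxyeudesm-4(15)-en-8-one (7β-isopropyl), via C8 tetrabutylammonium enolate 15 (not isolated)
Conditions: Bu4NF (1.1 equiv), AcOH (1.2 equiv), THF, −20 °C; then K2CO3, MeOH, 23 °C
Reagents that add atoms: none
Why: Fluoride cleaves the Si–O bond of the silyl enol ether much faster than that of the hindered alkyl TBS ether and acetic acid protonates the enolate; carbonate in methanol then places C7 under thermodynamic control through the same enolate, so the isopropyl group ends equatorial (7β) on the rigid trans-decalin.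

Step 14
Reactants: 16 1β-(tert-butyldimethylsilyloxy)-3β-hydroxyeudesm-4(15)-en-8-one
Product: 17 1β-(tert-butyldimethylsilyloxy)eudesm-4(15)-ene-3β,8α-diol
Conditions: Li, NH3 (l)/THF, EtOH, −78 °C; NH4Cl
Reagents that add atoms: none
Why: Dissolving-metal ketone reduction passes through the ketyl radical anion and carbanion to the thermodynamically preferred alcohol, giving the equatorial 8α-hydroxyl trans to the isopropyl group; a hydride reagent would be forced to the α side by the 1,3-related axial C14 methyl and would give the axial 8β-ol, while the isolated alkene, the allylic alkoxide and the silyl ether are inert.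

Step 15
Reactants: 18 caffeic acid
Product: 20 (E)-3,4-bis(tert-butyldimethylsilyloxy)cinnamic acid, via tris-TBS caffeate 19 (not isolated)
Conditions: TBSCl (3.5 equiv), imidazole (7 equiv), DMF, 23 °C; then AcOH/THF/H2O, 23 °C
Reagents that add atoms: tert-butyldimethylsilyl chloride, CC(C)(C)[Si](C)(C)Cl
Why: Exhaustive silylation followed by selective hydrolysis of the labile silyl ester in aqueous acetic acid leaves both aryl silyl ethers and the E alkene untouched.

Step 16
Reactants: 17 1β-(tert-butyldimethylsilyloxy)eudesm-4(15)-ene-3β,8α-diol; 20 (E)-3,4-bis(tert-butyldimethylsilyloxy)cinnamic acid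
Product: 21 1β-(tert-butyldimethylsilyloxy)-8α-hydroxyeudesm-4(15)-en-3β-yl (E)-3,4-bis(tert-butyldimethylsilyloxy)cinnamate
Conditions: 20 (1.0 equiv, slow addition), DCC (1.1 equiv), DMAP (0.1 equiv), CH2Cl2, −20 → 0 °C
Reagents that add atoms: none
Why: Steglich esterification with one equivalent of acid at low temperature should acylate O3, since the C3 hydroxyl is allylic and flanked only by a CH2 group and the sp2 C4, whereas the C8 hydroxyl is screened by the neighbouring isopropyl group as in menthol; no stereocentre is touched.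

Step 17
Reactants: 21 protected 3-caffeate
Product: 22 1β,8α-dihydroxyeudesm-4(15)-en-3β-yl (E)-caffeate (CNP0264533.1)
Conditions: HF·pyridine, pyridine, THF, 0 → 23 °C, Ar
Reagents that add atoms: none
Why: Fluoride desilylation under mildly acidic, oxygen-free conditions removes the two aryl silyl ethers and the C1 silyl ether without ester cleavage, acyl migration or oxidation of the catechol.

**Compound list**
1 | 2-methoxy-5-methylphenol | COc1ccc(C)cc1O | starting material
2 | 2-methoxy-5-methyl-1,4-benzoquinone | COC1=CC(=O)C(C)=CC1=O | intermediate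
3 | isovaleraldehyde | CC(C)CC=O | starting material
4 | 2-isopropylacrolein | C=C(C=O)C(C)C | intermediate
5 | 3-isopropylbut-3-en-2-ol (racemic) | CC(O)C(=C)C(C)C | intermediate
6 | 3-isopropylbut-3-en-2-one | CC(=O)C(=C)C(C)C | intermediate
7 | 2-(triisopropylsilyloxy)-3-isopropylbuta-1,3-diene | C=C(O[Si](C(C)C)(C(C)C)C(C)C)C(=C)C(C)C | intermediate
8 | cis-fused adduct; 3-methoxy-8-(triisopropylsilyloxy)-15-nor-5β-eudesma-2,7-diene-1,4-dione (5S,10R) | O=C1C(OC)=CC(=O)[C@]2(C)CC(O[Si](C(C)C)(C(C)C)C(C)C)=C(C(C)C)C[C@H]12 | intermediate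
9 | trans-fused 3-methoxy-8-(triisopropylsilyloxy)-15-nor-5α-eudesma-2,7-diene-1,4-dione (5R,10R) | O=C1C(OC)=CC(=O)[C@]2(C)CC(O[Si](C(C)C)(C(C)C)C(C)C)=C(C(C)C)C[C@@H]12 | intermediate
10 | 3-methoxy-8-(triisopropylsilyloxy)eudesma-2,4(15),7-trien-1-one (5α-H; 10β-CH3) | C=C1C(OC)=CC(=O)[C@]2(C)CC(O[Si](C(C)C)(C(C)C)C(C)C)=C(C(C)C)C[C@@H]12 | intermediate
11 | 3-methoxy-8-(triisopropylsilyloxy)eudesma-2,4(15),7-trien-1β-ol | C=C1C(OC)=C[C@@H](O)[C@]2(C)CC(O[Si](C(C)C)(C(C)C)C(C)C)=C(C(C)C)C[C@@H]12 | intermediate
12 | 1β-(tert-butyldimethylsilyloxy)-3-methoxy-8-(triisopropylsilyloxy)eudesma-2,4(15),7-triene | C=C1C(OC)=C[C@@H](O[Si](C)(C)C(C)(C)C)[C@]2(C)CC(O[Si](C(C)C)(C(C)C)C(C)C)=C(C(C)C)C[C@@H]12 | intermediate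
13 | 1β-(tert-butyldimethylsilyloxy)-8-(triisopropylsilyloxy)eudesma-4(15),7-dien-3-one | C=C1C(=O)C[C@@H](O[Si](C)(C)C(C)(C)C)[C@]2(C)CC(O[Si](C(C)C)(C(C)C)C(C)C)=C(C(C)C)C[C@@H]12 | intermediate
14 | 1β-(tert-butyldimethylsilyloxy)-8-(triisopropylsilyloxy)eudesma-4(15),7-dien-3β-ol | C=C1[C@@H](O)C[C@@H](O[Si](C)(C)C(C)(C)C)[C@]2(C)CC(O[Si](C(C)C)(C(C)C)C(C)C)=C(C(C)C)C[C@@H]12 | intermediate
15 | C8 tetrabutylammonium enolate of ketone 16 | C=C1[C@@H](O)C[C@@H](O[Si](C)(C)C(C)(C)C)[C@]2(C)CC([O-])=C(C(C)C)C[C@@H]12.CCCC[N+](CCCC)(CCCC)CCCC | intermediate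
16 | 1β-(tert-butyldimethylsilyloxy)-3β-hydroxyeudesm-4(15)-en-8-one (7β-isopropyl) | C=C1[C@@H](O)C[C@@H](O[Si](C)(C)C(C)(C)C)[C@]2(C)CC(=O)[C@@H](C(C)C)C[C@@H]12 | intermediate
17 | 1β-(tert-butyldimethylsilyloxy)eudesm-4(15)-ene-3β,8α-diol | C=C1[C@@H](O)C[C@@H](O[Si](C)(C)C(C)(C)C)[C@]2(C)C[C@H](O)[C@@H](C(C)C)C[C@@H]12 | intermediate
18 | caffeic acid | O=C(O)/C=C/c1ccc(O)c(O)c1 | starting material
19 | tert-butyldimethylsilyl (E)-3,4-bis(tert-butyldimethylsilyloxy)cinnamate | CC(C)(C)[Si](C)(C)OC(=O)/C=C/c1ccc(O[Si](C)(C)C(C)(C)C)c(O[Si](C)(C)C(C)(C)C)c1 | intermediate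
20 | (E)-3,4-bis(tert-butyldimethylsilyloxy)cinnamic acid | O=C(O)/C=C/c1ccc(O[Si](C)(C)C(C)(C)C)c(O[Si](C)(C)C(C)(C)C)c1 | intermediate
21 | 1β-(tert-butyldimethylsilyloxy)-8α-hydroxyeudesm-4(15)-en-3β-yl (E)-3,4-bis(tert-butyldimethylsilyloxy)cinnamate | C=C1[C@@H](OC(=O)/C=C/c2ccc(O[Si](C)(C)C(C)(C)C)c(O[Si](C)(C)C(C)(C)C)c2)C[C@@H](O[Si](C)(C)C(C)(C)C)[C@]2(C)C[C@H](O)[C@@H](C(C)C)C[C@@H]12 | intermediate
22 | 1β,8α-dihydroxyeudesm-4(15)-en-3β-yl (E)-caffeate, CNP0264533.1 | C=C1[C@@H](OC(=O)/C=C/c2ccc(O)c(O)c2)C[C@@H](O)[C@]2(C)C[C@H](O)[C@@H](C(C)C)C[C@@H]12 | target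

**Count and risks**

Total step count: 17. Longest linear sequence: 15 steps (steps 2 to 14, then 16 and 17, from isovaleraldehyde).

Steps most likely to fail:

Step 6. The chiral titanium chelate may discriminate poorly between the two quinone faces, or the Lewis acid may strip the silyl enol ether from the diene before cycloaddition. The fallback gives up asymmetric induction and moves absolute control to a resolution. Setting out from quinone 2 and diene 7, a thermal cycloaddition (toluene, 80 °C, sealed vessel), whose orientation is governed by the same C4 carbonyl because C1=O is a vinylogous ester, would give the racemic cis-fused adduct F1. DBU in CH2Cl2 would epimerise it to the racemic trans-fused enedione F2. Preparative chromatography on a chiral stationary phase (supercritical CO2/iPrOH) would then supply the (10R) enantiomer, which re-enters the route as compound 9.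

Step 11. The silyl enol ether may be hydrolysed together with the methyl enol ether, or the freshly formed α-methylene ketone may be lost by β-elimination of the C1 silyloxy group or by self-addition. The fallback reverses the order of unmasking, so that no selectivity between the two enol ethers is needed and the discrimination is moved to the carbonyl groups. Setting out from compound 12, Bu4NF/AcOH in THF at −20 °C followed by K2CO3 in MeOH would cleave only the silyl enol ether and give 1β-(tert-butyldimethylsilyloxy)-3-methoxyeudesma-2,4(15)-dien-8-one F3 with the methoxydiene intact. Oxalic acid on wet SiO2 would then give 1β-(tert-butyldimethylsilyloxy)eudesm-4(15)-ene-3,8-dione F4. A Luche reduction with a deficiency of NaBH4 at −78 °C would reduce the conjugated C3 carbonyl in preference to the saturated C8 ketone, which is hindered by the α-isopropyl group and by C14, and would return the route at compound 16.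

Step 16. Acylation may not distinguish O3 from O8 well enough, leading to mixtures that include the 8-ester and the diester. The fallback replaces site-selective acylation by a protecting-group differentiation based on allylic oxidation. Setting out from diol 17, MnO2 in CH2Cl2 would oxidise only the allylic C3 alcohol to 1β-(tert-butyldimethylsilyloxy)-8α-hydroxyeudesm-4(15)-en-3-one F5. TBSOTf/2,6-lutidine at −78 °C would cap O8 to give 1β,8α-bis(tert-butyldimethylsilyloxy)eudesm-4(15)-en-3-one F6. Luche reduction would restore the equatorial alcohol as 1β,8α-bis(tert-butyldimethylsilyloxy)eudesm-4(15)-en-3β-ol F7. DCC/DMAP esterification with acid 20 would give the fully silylated 3β-caffeate F8, and HF·pyridine would remove all four silyl groups to reach compound 22.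

Further compounds
F1 | step 6 | racemic cis-fused adduct (both enantiomers) | O=C1C(OC)=CC(=O)[C@]2(C)CC(O[Si](C(C)C)(C(C)C)C(C)C)=C(C(C)C)C[C@H]12.O=C1C(OC)=CC(=O)[C@@]2(C)CC(O[Si](C(C)C)(C(C)C)C(C)C)=C(C(C)C)C[C@@H]12
F2 | step 6 | racemic trans-fused enedione (both enantiomers) | O=C1C(OC)=CC(=O)[C@]2(C)CC(O[Si](C(C)C)(C(C)C)C(C)C)=C(C(C)C)C[C@@H]12.O=C1C(OC)=CC(=O)[C@@]2(C)CC(O[Si](C(C)C)(C(C)C)C(C)C)=C(C(C)C)C[C@H]12
F3 | step 11 | 1β-(tert-butyldimethylsilyloxy)-3-methoxyeudesma-2,4(15)-dien-8-one (7β-isopropyl) | C=C1C(OC)=C[C@@H](O[Si](C)(C)C(C)(C)C)[C@]2(C)CC(=O)[C@@H](C(C)C)C[C@@H]12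
F4 | step 11 | 1β-(tert-butyldimethylsilyloxy)eudesm-4(15)-ene-3,8-dione (7β-isopropyl) | C=C1C(=O)C[C@@H](O[Si](C)(C)C(C)(C)C)[C@]2(C)CC(=O)[C@@H](C(C)C)C[C@@H]12
F5 | step 16 | 1β-(tert-butyldimethylsilyloxy)-8α-hydroxyeudesm-4(15)-en-3-one | C=C1C(=O)C[C@@H](O[Si](C)(C)C(C)(C)C)[C@]2(C)C[C@H](O)[C@@H](C(C)C)C[C@@H]12
F6 | step 16 | 1β,8α-bis(tert-butyldimethylsilyloxy)eudesm-4(15)-en-3-one | C=C1C(=O)C[C@@H](O[Si](C)(C)C(C)(C)C)[C@]2(C)C[C@H](O[Si](C)(C)C(C)(C)C)[C@@H](C(C)C)C[C@@H]12
F7 | step 16 | 1β,8α-bis(tert-butyldimethylsilyloxy)eudesm-4(15)-en-3β-ol | C=C1[C@@H](O)C[C@@H](O[Si](C)(C)C(C)(C)C)[C@]2(C)C[C@H](O[Si](C)(C)C(C)(C)C)[C@@H](C(C)C)C[C@@H]12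
F8 | step 16 | 1β,8α-bis(tert-butyldimethylsilyloxy)eudesm-4(15)-en-3β-yl (E)-3,4-bis(tert-butyldimethylsilyloxy)cinnamate | C=C1[C@@H](OC(=O)/C=C/c2ccc(O[Si](C)(C)C(C)(C)C)c(O[Si](C)(C)C(C)(C)C)c2)C[C@@H](O[Si](C)(C)C(C)(C)C)[C@]2(C)C[C@H](O[Si](C)(C)C(C)(C)C)[C@@H](C(C)C)C[C@@H]12
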